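I decided to follow the specific loss rate s of starting material, its rate of loss per unit of what stands, and to leave the concentrations aside until the end.

| flask | starting material | partner | protic impurity | remark | time |
|---|---|---|---|---|---|
| ochre | 0.37 M | 0.37 M | 0.025 M | run made earlier |  |
| blue | 0.37 M | 0.37 M | 0.055 M | run made earlier |  |
| teal | 0.74 M | 0.37 M | 0.037 M | run made earlier |  |
| eta | 0.37 M | 0.370 M | 0.0370 M |  | 4.0 min |
| zeta | 0.37 M | 0.370 M | 0.0370 M |  | 6.0 min |

| run | time / min | starting material / % | reactive form / % | target / % |
|---|---|---|---|---|
| ochre | 0.333 | 90.9 | 2.6 | 3.0 |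
| ochre | 0.667 | 84.9 | 2.2 | 7.2 |
| ochre | 1.00 | 79.5 | 3.0 | 11.9 |
| ochre | 2.00 | 66.8 | 2.6 | 23.9 |
| ochre | 4.00 | 49.2 | 1.6 | 42.0 |
| blue | 0.333 | 86.7 | 1.8 | 2.5 |
| blue | 1.00 | 72.8 | 2.4 | 11.5 |
| blue | 2.00 | 61.4 | 0.8 | 22.7 |
| blue | 3.00 | 52.1 | 2.2 | 30.7 |
| blue | 4.00 | 44.7 | 2.8 | 37.9 |
| teal | 0.833 | 83.6 | 2.2 | 9.4 |
| teal | 1.50 | 74.5 | 3.3 | 17.2 |
| teal | 2.50 | 64.1 | 3.1 | 28.1 |
| teal | 3.00 | 58.9 | 3.4 | 31.5 |
| teal | 4.00 | 50.3 | 4.8 | 38.8 |

(each reading ± 0.5 percentage points)

- what is said of target includes crystals
- crystals is a solid; its amount is given per volume of the solution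
- steps thought possible: starting material <-> reactive form; starting material + protic impurity -> quenched substrate; crystals <-> target; partner + reactive form -> target

* which of these there is most of at the end, counted by the starting material in it, eta (target / reactive form / starting material)
* which of these there is most of at the end, counted by the starting material in it, zeta (target / reactive form / starting material)
* how much there is at the end of the one of these that leads, in percent of the starting material charged: eta
* how much there is at the end of the one of these that leads, in percent of the starting material charged: zeta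

At the start, s read 0.287 min⁻¹ in the ochre run, with c(protic impurity) at 0.025 M, and 0.429 min⁻¹ in the blue run, with 0.055 M. A straight line through both reads 0.168 min⁻¹ at zero impurity and 0.343 min⁻¹ at the 0.0370 M of eta and zeta. From 2.00 min to 4.00 min, ochre gave 0.153 min⁻¹ and blue 0.159 min⁻¹, close together despite their different impurity charges. I called the late specific rate, a pseudo-first-order constant, the tail constant; the mean of these readings is 0.156 min⁻¹.

I counted the early end as a toll on the charge. At its last reading, the blue run lacked 14.6% of its charge, against an impurity charge equal to 14.9% of the starting material, so I set the toll for eta at 10.0%. Interpolating ochre and blue by impurity, I put eta's starting material at 47.4% and its reactive form at 2.08%. Thus s slows by a factor 2.20 and the amount by 2.11. By the balance I put eta's target at 40.5%, so in my reckoning starting material leads. Joining the tail on, I put zeta at 34.7% starting material and 53.2% target, so in my reckoning target leads.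

The forecast gave starting material at 47.4% for eta, and target at 53.3% for zeta, holding that “forming the reactive form is rate-limiting”.

The flask gives starting material at 47.3% in eta, and target at 53.5% in zeta.

    starting material ⇌ reactive form (K = 1.90, k = 0.00270 s⁻¹)
    starting material + protic impurity → quenched substrate (k = 0.130 L mol⁻¹ s⁻¹)
    crystals ⇌ target, rate k3*(cs3 - [target]) while solid is left; crystals form when [target] > cs3 (solubility = 0.160 M, k = 0.860 s⁻¹)
    partner + reactive form → target (k = 0.270 L mol⁻¹ s⁻¹)

Zeta holds less starting material than eta because of its longer time: read at eta's time, zeta would stand at 47.3% instead of 34.5%, a gap of 13 percentage points. In eta, the tail constant carries 65.0% at 2.00 min to 47.6% at 4.0 min, where eta holds 47.3%. In zeta, it carries 55.4% at 3.00 min to 34.7% at 6.0 min, where zeta holds 34.5%.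

The numbers in the tables were computed with made-up constants; the scatter is artificial.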